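Everything rests on cutting the lactone ring B (C1, O2, C3, C4, C4a, C8a) at C4–C4a and O2–C3. The feature exploited is that in arene ring A, C4a is the only unsubstituted carbon ortho to the carboxyl carbon C1 once O8 is capped as a methyl ether. A carboxylate-directed C–H annulation of a benzoic acid bearing the future C6 and C8 methoxy groups with an α-keto sulfoxonium ylide therefore forges both bonds and closes ring B as an isocoumarin in one operation. The ylide carries the whole side chain, its ketone masked as a dioxolane. Asymmetric hydrogenation of the flat C3=C4 bond then sets (R)-C3, and two deprotections finish.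

Key step: step 4

Assumption: the sense of induction of the chiral ruthenium catalyst in step 5 is confirmed on a small scale against the racemate; should the ligand pair written there deliver the (S)-lactone, the mirror-image ligand pair is used.

Step 1
Reactants: 1 methyl 8-chloro-8-oxooctanoate; 2 butylmagnesium chloride
Product: 3 methyl 8-oxododecanoate
Conditions: Fe(acac)3 (3 mol%), THF, −78 °C, slow addition of 2 (1.1 equiv); aq NH4Cl quench at −78 °C
Reagents that add atoms: none
Why: Iron-catalysed acyl cross-coupling (Kumada-type ketone synthesis) of the acid chloride with the alkyl Grignard reagent is much faster at −78 °C than addition to the methyl ester or to the ketone formed, so the keto ester should result cleanly.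

Step 2
Reactants: 3 methyl 8-oxododecanoate
Product: 4 methyl 7-(2-butyl-1,3-dioxolan-2-yl)heptanoate
Conditions: ethylene glycol (3 equiv), p-TsOH·H2O (5 mol%), toluene, reflux, Dean–Stark trap; NaHCO3 work-up
Reagents that add atoms: ethylene glycol, OCCO
Why: Acid-catalysed ketalisation with azeotropic removal of water masks the ketone, which would otherwise be epoxidised by the sulfur ylide in step 3 and reduced by the hydrogenation catalyst in step 5.

Step 3
Reactants: 4 methyl 7-(2-butyl-1,3-dioxolan-2-yl)heptanoate
Product: 5 8-(2-butyl-1,3-dioxolan-2-yl)-1-[dimethyl(oxo)-λ6-sulfanylidene]octan-2-one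
Conditions: Me3S(O)I (3 equiv), KOtBu (3 equiv), THF, reflux 2 h; then 4, THF, reflux
Reagents that add atoms: trimethylsulfoxonium iodide, C[S+](C)(C)=O.[I-]
Why: Corey–Chaykovsky-type acyl substitution, in which the methylide adds to the ester, methoxide leaves and the acidic α-proton of the acylsulfoxonium salt is removed to give the stabilised β-keto sulfoxonium ylide, while the dioxolane is inert to base.

Step 4
Reactants: 5 8-(2-butyl-1,3-dioxolan-2-yl)-1-[dimethyl(oxo)-λ6-sulfanylidene]octan-2-one; 6 2,4-dimethoxybenzoic acid
Product: 9 3-[6-(2-butyl-1,3-dioxolan-2-yl)hexyl]-6,8-dimethoxy-1H-isochromen-1-one, via keto acid 7 (not isolated), via lactol 8 (not isolated)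
Conditions: 6 (1.5 equiv), [Cp*RhCl2]2 (2.5 mol%), AgSbF6 (10 mol%), NaOAc (1 equiv), 4 Å molecular sieves, ClCH2CH2Cl, 80 °C
Reagents that add atoms: none
Why: Chloride abstraction gives a cationic Cp*Rh carboxylate of trivalent rhodium that cleaves the C6–H bond of 6 by acetate-assisted concerted metalation–deprotonation to a five-membered rhodacycle; the ylide carbon binds, dimethyl sulfoxide leaves to give a rhodium carbene, and migratory insertion into the aryl–rhodium bond followed by protodemetalation releases keto acid 7. The carboxyl oxygen of 7 then adds to the ketone carbonyl in a 6-exo-trig closure to lactol 8, and loss of water gives the C3=C4 enol lactone, so ring B is closed through the O2–C3 bond after the C4–C4a bond has been made. The closest known reaction type is the Cp*Rh-catalysed, carboxylate-directed C–H acylmethylation/annulation of benzoic acids with sulfoxonium ylides to 3-substituted isocoumarins, which is redox-neutral and needs no external oxidant. No stereocentre is formed. The step needs regioselectivity for C6–H, secured because the other ortho position carries the methoxy group that becomes O8, and it needs the dioxolane to survive, which the acetate buffer, the aprotic solvent and the sieves that take up the water of condensation should secure. The cheap acid is used in excess so that the valuable ylide is consumed by cross-coupling and not by self-condensation.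

Step 5
Reactants: 9 3-[6-(2-butyl-1,3-dioxolan-2-yl)hexyl]-6,8-dimethoxy-1H-isochromen-1-one
Product: 10 (3R)-3-[6-(2-butyl-1,3-dioxolan-2-yl)hexyl]-6,8-dimethoxy-3,4-dihydro-1H-isochromen-1-one
Conditions: H2 (50 bar), chiral Ru catalyst (3 mol%) preformed from Ru(2-methylallyl)2(cod), (S,S)-SINpEt·HBF4, KOtBu and (S,S)-1,2-diphenylethylenediamine, NaOtBu (10 mol%), toluene, 25 °C
Reagents that add atoms: none
Why: Catalytic asymmetric hydrogenation of the enol-lactone C3=C4 bond by a chiral NHC–diamine hydride of divalent ruthenium is a known reaction type for 3-substituted isocoumarins; the chiral ligand sphere alone differentiates the two faces of the flat ring B and so sets (R)-C3 by catalyst control, while the ketal, the aryl ethers and the arene are untouched.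

Step 6
Reactants: 10 (3R)-3-[6-(2-butyl-1,3-dioxolan-2-yl)hexyl]-6,8-dimethoxy-3,4-dihydro-1H-isochromen-1-one
Product: 11 (3R)-6,8-dimethoxy-3-(7-oxoundecyl)-3,4-dihydro-1H-isochromen-1-one
Conditions: 2 M aq HCl/THF (1:4), 25 °C
Reagents that add atoms: water, O
Why: Acid-catalysed ketal hydrolysis through the oxocarbenium ion is fast for a dialkyl dioxolane, and the lactone, the aryl methyl ethers and the non-epimerisable C3 centre are stable to dilute acid at room temperature.

Step 7
Reactants: 11 (3R)-6,8-dimethoxy-3-(7-oxoundecyl)-3,4-dihydro-1H-isochromen-1-one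
Product: 12 (3R)-8-hydroxy-6-methoxy-3-(7-oxoundecyl)-3,4-dihydro-1H-isochromen-1-one
Conditions: BCl3 (1 M in CH2Cl2, 2.5 equiv), CH2Cl2, −78 to 0 °C; water work-up
Reagents that add atoms: none
Why: Chelation-controlled Lewis-acid ether cleavage, in which boron binds the lactone carbonyl and the peri C8 methoxy oxygen in a six-membered chelate and chloride removes that methyl group as chloromethane, while the non-chelated C6 ether, the ketone and C3 are left alone at low temperature.

Compound list
1 | methyl 8-chloro-8-oxooctanoate | COC(=O)CCCCCCC(=O)Cl | starting material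
2 | butylmagnesium chloride | CCCC[Mg]Cl | starting material
3 | methyl 8-oxododecanoate | CCCCC(=O)CCCCCCC(=O)OC | intermediate
4 | methyl 7-(2-butyl-1,3-dioxolan-2-yl)heptanoate | CCCCC1(OCCO1)CCCCCCC(=O)OC | intermediate
5 | 8-(2-butyl-1,3-dioxolan-2-yl)-1-[dimethyl(oxo)-λ6-sulfanylidene]octan-2-one | CCCCC1(OCCO1)CCCCCCC(=O)C=S(C)(C)=O | intermediate
6 | 2,4-dimethoxybenzoic acid | COc1ccc(C(=O)O)c(OC)c1 | starting material
7 | 2-[8-(2-butyl-1,3-dioxolan-2-yl)-2-oxooctyl]-4,6-dimethoxybenzoic acid (keto acid, not isolated) | CCCCC1(OCCO1)CCCCCCC(=O)Cc1cc(OC)cc(OC)c1C(=O)O | intermediate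
8 | 3-[6-(2-butyl-1,3-dioxolan-2-yl)hexyl]-3-hydroxy-6,8-dimethoxy-3,4-dihydro-1H-isochromen-1-one (lactol, racemic, not isolated) | CCCCC1(OCCO1)CCCCCCC2(O)Cc3cc(OC)cc(OC)c3C(=O)O2 | intermediate
9 | 3-[6-(2-butyl-1,3-dioxolan-2-yl)hexyl]-6,8-dimethoxy-1H-isochromen-1-one | CCCCC1(OCCO1)CCCCCCC2=Cc3cc(OC)cc(OC)c3C(=O)O2 | intermediate
10 | (3R)-3-[6-(2-butyl-1,3-dioxolan-2-yl)hexyl]-6,8-dimethoxy-3,4-dihydro-1H-isochromen-1-one | CCCCC1(OCCO1)CCCCCC[C@@H]2Cc3cc(OC)cc(OC)c3C(=O)O2 | intermediate
11 | (3R)-6,8-dimethoxy-3-(7-oxoundecyl)-3,4-dihydro-1H-isochromen-1-one | CCCCC(=O)CCCCCC[C@@H]1Cc2cc(OC)cc(OC)c2C(=O)O1 | intermediate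
12 | (3R)-8-hydroxy-6-methoxy-3-(7-oxoundecyl)-3,4-dihydro-1H-isochromen-1-one | CCCCC(=O)CCCCCC[C@@H]1Cc2cc(OC)cc(O)c2C(=O)O1 | target

Total step count: 7. Longest linear sequence: 7 steps (1 to 12 through steps 1–7; acid 6 is bought and enters at step 4).

Steps most likely to fail

1. Step 4. Carbene transfer from an alkyl keto ylide may be sluggish, the ylide may be lost to self-condensation or protonolysis, and the dioxolane may be partly cleaved by the acidic medium. The fallback uses known chemistry and sets out from ketal ester 4. Purchased 2,4-dimethoxy-6-methylbenzoic acid (Cc1cc(OC)cc(OC)c1C(=O)O) is doubly deprotonated with LDA (2.2 equiv per acid, THF, −78 to 0 °C) to lithium 2-(lithiomethyl)-4,6-dimethoxybenzoate F1. Two equivalents of F1 are treated with 4 at −78 °C in a Claisen-type acylation of the laterally lithiated toluate, the second equivalent taking up the acidic proton of the product. Careful acidification to pH 4 with cold dilute HCl gives keto acid 7, now isolated. Warming 7 with Ac2O and NaOAc at 80 °C cyclodehydrates it to isocoumarin 9, where the route is rejoined.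

2. Step 5. Facial selectivity on the electron-rich, long-chain enol lactone may be poor, or conversion incomplete. The fallback sets out from isocoumarin 9. Hydrogenation over Pd/C (10% palladium on carbon; H2 1 atm, EtOAc, 25 °C) should give racemic 3-[6-(2-butyl-1,3-dioxolan-2-yl)hexyl]-6,8-dimethoxy-3,4-dihydro-1H-isochromen-1-one F2. Preparative chromatography on a chiral stationary phase (amylose tris(3,5-dimethylphenylcarbamate), hexane/i-PrOH) then separates the (R)-enantiomer, which is 10, and the route continues from there.

3. Step 3. Acyl substitution at the unactivated, enolisable methyl ester may stall through competing enolisation and slow addition. The fallback sets out from ester 4. Saponification (LiOH, THF/H2O; acidify only to pH 5) gives 7-(2-butyl-1,3-dioxolan-2-yl)heptanoic acid F3. Coupling with 4-nitrophenol (EDC·HCl, DMAP cat., CH2Cl2) gives the activated 4-nitrophenyl 7-(2-butyl-1,3-dioxolan-2-yl)heptanoate F4. F4 reacts with dimethylsulfoxonium methylide (Me3S(O)I, KOtBu, THF, 0 to 25 °C) to give ylide 5, where the route is rejoined.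

Further compounds
F1 | step 4 | lithium 2-(lithiomethyl)-4,6-dimethoxybenzoate | [Li]Cc1cc(OC)cc(OC)c1C(=O)O[Li]
F2 | step 5 | racemic 3-[6-(2-butyl-1,3-dioxolan-2-yl)hexyl]-6,8-dimethoxy-3,4-dihydro-1H-isochromen-1-one | CCCCC1(OCCO1)CCCCCCC2Cc3cc(OC)cc(OC)c3C(=O)O2
F3 | step 3 | 7-(2-butyl-1,3-dioxolan-2-yl)heptanoic acid | CCCCC1(OCCO1)CCCCCCC(=O)O
F4 | step 3 | 4-nitrophenyl 7-(2-butyl-1,3-dioxolan-2-yl)heptanoate | CCCCC1(OCCO1)CCCCCCC(=O)Oc1ccc(cc1)[N+](=O)[O-]
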